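Everything rests on cutting two bonds at once on the γ-lactone (O1, C2=O, C3, C4, C5): C4–CH3 and C3–alkenyl. The ring carries an all-trans array (C3 alkenyl, C4 methyl, C5 dienyl), so the lone C5 stereocentre of a flat butenolide can dictate C4 and then C3, each new group entering trans to its neighbour. In one operation a methylcuprate adds to C4 and the enolate, passed to zinc, is alkenylated at C3 under palladium catalysis by the complete side-arm bromide carrying the masked ketol. The precursor is the (5S)-5-dienylbutenolide with the side-chain stereocentre in place as a silyl ether, reached by asymmetric propiolate addition to a dienal.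

Key step: step 17

Assumption: in step 8 the (S,S) antipode of ProPhenol is taken to deliver the alkynyl group to the Si face of the dienal carbonyl (4R alcohol); this sense was not confirmed and should be checked on the first run (Mosher esters), the (R,R) ligand being used if it proves opposite.

**Butenolide arm (steps 1–9)**

Step 1
Reactants: 1 (4R)-4-benzyl-1,3-oxazolidin-2-one; 2 hexanoyl chloride
Product: 3 (4R)-4-benzyl-3-hexanoyl-1,3-oxazolidin-2-one
Conditions: Et3N, DMAP (cat.), CH2Cl2, 0 °C → rt
Reagents that add atoms: none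
Why: N-acylation of the oxazolidinone by an acid chloride under DMAP nucleophilic catalysis is routine and creates no stereocentre.

Step 2
Reactants: 3 (4R)-4-benzyl-3-hexanoyl-1,3-oxazolidin-2-one
Product: 5 (4R)-4-benzyl-3-[(2S)-2-(hydroxymethyl)hexanoyl]-1,3-oxazolidin-2-one, via chlorotitanium Z-enolate 4 (not isolated)
Conditions: TiCl4, i-Pr2NEt, CH2Cl2, 0 °C; then 1,3,5-trioxane, TiCl4, 0 °C
Reagents that add atoms: 1,3,5-trioxane, C1OCOCO1
Why: Auxiliary-controlled enolate alkylation (Evans type), in which the chelated Z-enolate 4 should be hydroxymethylated by TiCl4-activated trioxane on the face away from the benzyl group, setting the 2S centre that becomes the side-chain stereocentre.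

Step 3
Reactants: 5 (4R)-4-benzyl-3-[(2S)-2-(hydroxymethyl)hexanoyl]-1,3-oxazolidin-2-one
Product: 6 (4R)-4-benzyl-3-[(2S)-2-(tert-butyldimethylsilyloxymethyl)hexanoyl]-1,3-oxazolidin-2-one
Conditions: TBSCl, imidazole, DMF, 0 °C → rt
Reagents that add atoms: tert-butyldimethylsilyl chloride, CC(C)(C)[Si](C)(C)Cl
Why: Imidazole-promoted silylation of a primary alcohol is standard, and the mild base should not trigger retro-aldol loss of formaldehyde or epimerisation.

Step 4
Reactants: 6 (4R)-4-benzyl-3-[(2S)-2-(tert-butyldimethylsilyloxymethyl)hexanoyl]-1,3-oxazolidin-2-one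
Product: 7 (2R)-2-(tert-butyldimethylsilyloxymethyl)hexan-1-ol
Conditions: LiBH4, MeOH (1 equiv), THF, 0 °C
Reagents that add atoms: none
Why: Reductive cleavage of the N-acyloxazolidinone with LiBH4 should give the primary alcohol and return the auxiliary without touching the α-centre or the silyl ether (the descriptor changes only through CIP priorities).

Step 5
Reactants: 7 (2R)-2-(tert-butyldimethylsilyloxymethyl)hexan-1-ol
Product: 8 (2S)-2-(tert-butyldimethylsilyloxymethyl)hexanal
Conditions: Dess–Martin periodinane, NaHCO3, CH2Cl2, 0 °C → rt; used crude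
Reagents that add atoms: none
Why: Buffered Dess–Martin oxidation stops at the aldehyde and is mild enough to preserve the α-stereocentre and avoid β-elimination of the silyloxy group.

Step 6
Reactants: 8 (2S)-2-(tert-butyldimethylsilyloxymethyl)hexanal
Product: 9 (2E,4R)-4-(tert-butyldimethylsilyloxymethyl)oct-2-enal
Conditions: Ph3P=CHCHO, toluene, 80 °C
Reagents that add atoms: (triphenylphosphoranylidene)acetaldehyde, O=CC=P(c1ccccc1)(c1ccccc1)c1ccccc1
Why: Wittig olefination with the formyl-stabilised ylide should give the E-enal, the weakly basic ylide sparing the α-centre and the less electrophilic product resisting a second homologation.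

Step 7
Reactants: 9 (2E,4R)-4-(tert-butyldimethylsilyloxymethyl)oct-2-enal
Product: 10 (2E,4E,6R)-6-(tert-butyldimethylsilyloxymethyl)-2-methyldeca-2,4-dienal
Conditions: Ph3P=C(CH3)CHO, toluene, 100 °C
Reagents that add atoms: 2-(triphenylphosphoranylidene)propanal, CC(C=O)=P(c1ccccc1)(c1ccccc1)c1ccccc1
Why: Wittig olefination with the α-methyl formyl-stabilised ylide should give the E trisubstituted alkene, and the hindered α-branched dienal formed does not react further.

Step 8
Reactants: 10 (2E,4E,6R)-6-(tert-butyldimethylsilyloxymethyl)-2-methyldeca-2,4-dienal; 11 methyl propiolate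
Product: 12 methyl (4R,5E,7E,9R)-9-(tert-butyldimethylsilyloxymethyl)-4-hydroxy-5-methyltrideca-5,7-dien-2-ynoate
Conditions: (S,S)-ProPhenol (20 mol %), Me2Zn (3 equiv), Ph3P=O (40 mol %), 11 (3 equiv), toluene, 0 → 4 °C
Reagents that add atoms: none
Why: Catalytic asymmetric alkynylation in which the dinuclear zinc complex formed from Me2Zn and ProPhenol binds both the aldehyde and the alkynylzinc and transfers the alkynyl group to one carbonyl face, so that C4 is set as R by catalyst control, the remote C9 centre having no influence.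

Step 9
Reactants: 12 methyl (4R,5E,7E,9R)-9-(tert-butyldimethylsilyloxymethyl)-4-hydroxy-5-methyltrideca-5,7-dien-2-ynoate
Product: 14 (5S)-5-[(2E,4E,6R)-6-(tert-butyldimethylsilyloxymethyl)deca-2,4-dien-2-yl]furan-2(5H)-one, via Z-hydroxy enoate 13 (not isolated)
Conditions: H2 (1 atm), Pd/CaCO3 poisoned with Pb(OAc)2 (Lindlar catalyst), quinoline, EtOAc, rt; then PPTS (cat.), CH2Cl2, rt
Reagents that add atoms: none
Why: Lindlar semihydrogenation should add hydrogen cis to the electron-poor alkyne while sparing the conjugated diene, and the Z-γ-hydroxy enoate 13 then lactonises without touching the carbinol centre (R becomes S only through CIP priorities).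

**Ketol arm (steps 10–16)**

Step 10
Reactants: 15 methacrolein
Product: 17 (2E)-3-bromo-2-methylprop-2-enal, via dibromide 16 (not isolated)
Conditions: Br2, CH2Cl2, −78 → 0 °C; then Et3N, 0 °C → rt
Reagents that add atoms: bromine, BrBr
Why: Bromine addition to the alkene followed by amine-induced dehydrobromination should give the conjugated β-bromo enal, the E isomer (Br trans to CHO) being the thermodynamic one.

Step 11
Reactants: 17 (2E)-3-bromo-2-methylprop-2-enal
Product: 19 (2E,4E)-5-bromo-4-methylpenta-2,4-dienal, via N-cyclohexyl azadiene 18 (not isolated)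
Conditions: diethyl [2-(cyclohexylamino)vinyl]phosphonate, NaH, THF, 0 °C → rt; then aq. oxalic acid, rt
Reagents that add atoms: diethyl [2-(cyclohexylamino)vinyl]phosphonate, CCOP(=O)(OCC)C=CNC1CCCCC1; water, O
Why: Horner–Wadsworth–Emmons formyl olefination with the metallated enamine phosphonate gives the E-azadiene 18, which cannot be homologated a second time, and mild acid hydrolysis should release the E,E-dienal.

Step 12
Reactants: 19 (2E,4E)-5-bromo-4-methylpenta-2,4-dienal; 20 (4R)-4-benzyl-3-propanoyl-1,3-oxazolidin-2-one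
Product: 22 (4R)-4-benzyl-3-[(2R,3S,4E,6E)-7-bromo-3-hydroxy-2,6-dimethylhepta-4,6-dienoyl]-1,3-oxazolidin-2-one, via boron Z-enolate 21 (not isolated)
Conditions: 20, Bu2BOTf, i-Pr2NEt, CH2Cl2, 0 °C; then 19, −78 → 0 °C; H2O2, MeOH, pH 7 buffer, 0 °C
Reagents that add atoms: none
Why: Evans syn-aldol reaction in which the Z-boron enolate 21 reacts through a closed chair transition state on the face away from the benzyl group, setting 2R and 3S (syn) by auxiliary control.

Step 13
Reactants: 22 (4R)-4-benzyl-3-[(2R,3S,4E,6E)-7-bromo-3-hydroxy-2,6-dimethylhepta-4,6-dienoyl]-1,3-oxazolidin-2-one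
Product: 23 (2R,3S,4E,6E)-7-bromo-3-hydroxy-N-methoxy-N,2,6-trimethylhepta-4,6-dienamide
Conditions: MeONHMe·HCl, AlMe3, CH2Cl2, −20 → 0 °C
Reagents that add atoms: N,O-dimethylhydroxylamine hydrochloride, CNOC.Cl
Why: Aluminium-amide transamidation to the Weinreb amide is assisted by the free β-hydroxyl and should leave both stereocentres and the alkenyl bromide untouched.

Step 14
Reactants: 23 (2R,3S,4E,6E)-7-bromo-3-hydroxy-N-methoxy-N,2,6-trimethylhepta-4,6-dienamide
Product: 24 (2R,3S,4E,6E)-7-bromo-N-methoxy-N,2,6-trimethyl-3-(triethylsilyloxy)hepta-4,6-dienamide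
Conditions: TESCl, imidazole, DMF, 0 °C
Reagents that add atoms: chlorotriethylsilane, CC[Si](Cl)(CC)CC
Why: Routine silylation of a secondary alcohol, the triethylsilyl ether being chosen so that it falls together with the ketal in the last step.

Step 15
Reactants: 24 (2R,3S,4E,6E)-7-bromo-N-methoxy-N,2,6-trimethyl-3-(triethylsilyloxy)hepta-4,6-dienamide
Product: 25 (3R,4S,5E,7E)-8-bromo-3,7-dimethyl-4-(triethylsilyloxy)octa-5,7-dien-2-one
Conditions: MeMgBr, THF, −78 → 0 °C; aq. NH4Cl
Reagents that add atoms: methylmagnesium bromide, C[Mg]Br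
Why: Weinreb ketone synthesis, in which the stable magnesium chelate prevents over-addition and the alkenyl bromide does not undergo halogen–magnesium exchange with MeMgBr at low temperature.

Step 16
Reactants: 25 (3R,4S,5E,7E)-8-bromo-3,7-dimethyl-4-(triethylsilyloxy)octa-5,7-dien-2-one
Product: 26 2-[(2R,3S,4E,6E)-7-bromo-6-methyl-3-(triethylsilyloxy)hepta-4,6-dien-2-yl]-2-methyl-1,3-dioxolane
Conditions: Me3SiOCH2CH2OSiMe3, Me3SiOTf (5 mol %), CH2Cl2, −78 → −20 °C; pyridine quench
Reagents that add atoms: 1,2-bis(trimethylsilyloxy)ethane, C[Si](C)(C)OCCO[Si](C)(C)C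
Why: Silyl-triflate-catalysed ketalisation with the bis-silylated diol is aprotic and cold, so it should mask the ketone (driven by hexamethyldisiloxane formation) without cleaving the silyl ether or epimerising the α-centre.

**Union and release (steps 17–18)**

Step 17
Reactants: 14 (5S)-5-[(2E,4E,6R)-6-(tert-butyldimethylsilyloxymethyl)deca-2,4-dien-2-yl]furan-2(5H)-one; 26 2-[(2R,3S,4E,6E)-7-bromo-6-methyl-3-(triethylsilyloxy)hepta-4,6-dien-2-yl]-2-methyl-1,3-dioxolane
Product: 29 (3S,4S,5S)-5-[(2E,4E,6R)-6-(tert-butyldimethylsilyloxymethyl)deca-2,4-dien-2-yl]-4-methyl-3-[(1E,3E,5S,6R)-2-methyl-6-(2-methyl-1,3-dioxolan-2-yl)-5-(triethylsilyloxy)hepta-1,3-dien-1-yl]oxolan-2-one, via lithium enolate 27 (not isolated), via chlorozinc enolate 28 (not isolated)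
Conditions: Me2CuLi (1.1 equiv, from MeLi and CuBr·SMe2), Et2O–THF, −78 °C; ZnCl2 (2 equiv), THF, −78 → 0 °C; then 26 (1.3 equiv), Pd2(dba)3 (2.5 mol %), P(t-Bu)3 (5 mol %), THF, 0 °C → rt
Reagents that add atoms: lithium dimethylcuprate, [Li+].C[Cu-]C
Why: Proposed new method: Me2CuLi should add methyl to C4 of butenolide 14 through a copper–alkene π-complex and a trivalent-copper σ-adduct on the face opposite the C5 dienyl group, leaving lithium enolate 27, which ZnCl2 converts into the less basic chlorozinc enolate 28. Oxidative addition of bromide 26 to monoligated zerovalent palladium with retention of the E geometry, transmetalation of 28 and reductive elimination then form the C3–C(sp2) bond. The closest known reaction types are the tandem cuprate addition–enolate alkylation of γ-substituted butenolides and the palladium-catalysed (Negishi-type) coupling of ester zinc enolates with aryl and alkenyl bromides; what is new is their union in one flask on a lactone enolate in the presence of copper. No ring is closed, the existing lactone serving as the template. C4 is controlled by the C5 substituent (methyl trans to dienyl) and C3 by the new C4 methyl (palladium, hence alkenyl, trans to it), the 3,4-trans isomer also being the thermodynamic one. The step needs 1,4-addition to outrun SN2' opening of the allylic C5–O bond and removal of the C5 proton, which the low temperature, the non-basic cuprate and the hindered allylic termini of the diene should secure, and it needs the zinc enolate to couple without meeting a carbonyl group, which the dioxolane of 26 secures.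

Step 18
Reactants: 29 (3S,4S,5S)-5-[(2E,4E,6R)-6-(tert-butyldimethylsilyloxymethyl)deca-2,4-dien-2-yl]-4-methyl-3-[(1E,3E,5S,6R)-2-methyl-6-(2-methyl-1,3-dioxolan-2-yl)-5-(triethylsilyloxy)hepta-1,3-dien-1-yl]oxolan-2-one
Product: 30 (3S,4S,5S)-5-[(2E,4E,6R)-6-(hydroxymethyl)deca-2,4-dien-2-yl]-3-[(1E,3E,5S,6R)-5-hydroxy-2,6-dimethyl-7-oxoocta-1,3-dien-1-yl]-4-methyloxolan-2-one
Conditions: 1 M aq. HCl–THF (1:3), 0 °C → rt
Reagents that add atoms: water, O
Why: Acid-catalysed hydrolysis should open the dioxolane through its oxocarbenium ion and cleave both silyl ethers in one operation, dilute acid at or below room temperature being expected to leave the ketol, the lactone and all six stereocentres untouched.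

**Compound list**

1 | (4R)-4-benzyl-1,3-oxazolidin-2-one | O=C1N[C@H](Cc2ccccc2)CO1 | starting material
2 | hexanoyl chloride | CCCCCC(Cl)=O | starting material
3 | (4R)-4-benzyl-3-hexanoyl-1,3-oxazolidin-2-one | CCCCCC(=O)N1[C@H](Cc2ccccc2)COC1=O | intermediate
4 | chlorotitanium Z-enolate of 3 | CCCC/C=C(\O[Ti](Cl)(Cl)Cl)N1[C@H](Cc2ccccc2)COC1=O | intermediate
5 | (4R)-4-benzyl-3-[(2S)-2-(hydroxymethyl)hexanoyl]-1,3-oxazolidin-2-one | CCCC[C@H](C(=O)N1[C@H](Cc2ccccc2)COC1=O)CO | intermediate
6 | (4R)-4-benzyl-3-[(2S)-2-(tert-butyldimethylsilyloxymethyl)hexanoyl]-1,3-oxazolidin-2-one | CCCC[C@H](C(=O)N1[C@H](Cc2ccccc2)COC1=O)CO[Si](C)(C)C(C)(C)C | intermediate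
7 | (2R)-2-(tert-butyldimethylsilyloxymethyl)hexan-1-ol | CCCC[C@H](CO)CO[Si](C)(C)C(C)(C)C | intermediate
8 | (2S)-2-(tert-butyldimethylsilyloxymethyl)hexanal | CCCC[C@H](C=O)CO[Si](C)(C)C(C)(C)C | intermediate
9 | (2E,4R)-4-(tert-butyldimethylsilyloxymethyl)oct-2-enal | CCCC[C@H](/C=C/C=O)CO[Si](C)(C)C(C)(C)C | intermediate
10 | (2E,4E,6R)-6-(tert-butyldimethylsilyloxymethyl)-2-methyldeca-2,4-dienal | CCCC[C@H](/C=C/C=C(\C)C=O)CO[Si](C)(C)C(C)(C)C | intermediate
11 | methyl propiolate | COC(=O)C#C | starting material
12 | methyl (4R,5E,7E,9R)-9-(tert-butyldimethylsilyloxymethyl)-4-hydroxy-5-methyltrideca-5,7-dien-2-ynoate | CCCC[C@H](/C=C/C=C(\C)[C@@H](O)C#CC(=O)OC)CO[Si](C)(C)C(C)(C)C | intermediate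
13 | methyl (2Z,4S,5E,7E,9R)-9-(tert-butyldimethylsilyloxymethyl)-4-hydroxy-5-methyltrideca-2,5,7-trienoate | CCCC[C@H](/C=C/C=C(\C)[C@@H](O)/C=C\C(=O)OC)CO[Si](C)(C)C(C)(C)C | intermediate
14 | (5S)-5-[(2E,4E,6R)-6-(tert-butyldimethylsilyloxymethyl)deca-2,4-dien-2-yl]furan-2(5H)-one | CCCC[C@H](/C=C/C=C(\C)[C@H]1OC(=O)C=C1)CO[Si](C)(C)C(C)(C)C | intermediate
15 | methacrolein | CC(=C)C=O | starting material
16 | 2,3-dibromo-2-methylpropanal (racemic) | O=CC(C)(Br)CBr | intermediate
17 | (2E)-3-bromo-2-methylprop-2-enal | O=C/C(C)=C/Br | intermediate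
18 | (2E,4E)-5-bromo-N-cyclohexyl-4-methylpenta-2,4-dien-1-imine | Br/C=C(C)/C=C/C=NC1CCCCC1 | intermediate
19 | (2E,4E)-5-bromo-4-methylpenta-2,4-dienal | Br/C=C(C)/C=C/C=O | intermediate
20 | (4R)-4-benzyl-3-propanoyl-1,3-oxazolidin-2-one | CCC(=O)N1[C@H](Cc2ccccc2)COC1=O | starting material
21 | dibutylboron Z-enolate of 20 | C/C=C(\OB(CCCC)CCCC)N1[C@H](Cc2ccccc2)COC1=O | intermediate
22 | (4R)-4-benzyl-3-[(2R,3S,4E,6E)-7-bromo-3-hydroxy-2,6-dimethylhepta-4,6-dienoyl]-1,3-oxazolidin-2-one | Br/C=C(C)/C=C/[C@H](O)[C@@H](C)C(=O)N1[C@H](Cc2ccccc2)COC1=O | intermediate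
23 | (2R,3S,4E,6E)-7-bromo-3-hydroxy-N-methoxy-N,2,6-trimethylhepta-4,6-dienamide | Br/C=C(C)/C=C/[C@H](O)[C@@H](C)C(=O)N(C)OC | intermediate
24 | (2R,3S,4E,6E)-7-bromo-N-methoxy-N,2,6-trimethyl-3-(triethylsilyloxy)hepta-4,6-dienamide | Br/C=C(C)/C=C/[C@H](O[Si](CC)(CC)CC)[C@@H](C)C(=O)N(C)OC | intermediate
25 | (3R,4S,5E,7E)-8-bromo-3,7-dimethyl-4-(triethylsilyloxy)octa-5,7-dien-2-one | Br/C=C(C)/C=C/[C@H](O[Si](CC)(CC)CC)[C@@H](C)C(C)=O | intermediate
26 | 2-[(2R,3S,4E,6E)-7-bromo-6-methyl-3-(triethylsilyloxy)hepta-4,6-dien-2-yl]-2-methyl-1,3-dioxolane | Br/C=C(C)/C=C/[C@H](O[Si](CC)(CC)CC)[C@@H](C)C1(C)OCCO1 | intermediate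
27 | lithium enolate of the (4S,5S)-4-methyl-5-dienyl lactone | CCCC[C@H](/C=C/C=C(\C)[C@H]1OC(O[Li])=C[C@@H]1C)CO[Si](C)(C)C(C)(C)C | intermediate
28 | chlorozinc enolate of the (4S,5S)-4-methyl-5-dienyl lactone | CCCC[C@H](/C=C/C=C(\C)[C@H]1OC(O[Zn]Cl)=C[C@@H]1C)CO[Si](C)(C)C(C)(C)C | intermediate
29 | fully protected target (name as in step 17) | CCCC[C@H](/C=C/C=C(\C)[C@H]1OC(=O)[C@@H](/C=C(C)/C=C/[C@H](O[Si](CC)(CC)CC)[C@@H](C)C2(C)OCCO2)[C@@H]1C)CO[Si](C)(C)C(C)(C)C | intermediate
30 | CNP0187795.2 (name as in step 18) | CCCC[C@H](/C=C/C=C(\C)[C@H]1OC(=O)[C@@H](/C=C(C)/C=C/[C@H](O)[C@@H](C)C(C)=O)[C@@H]1C)CO | target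

Total step count: 18. Longest linear sequence: 11 steps (steps 1–9, 17 and 18).

**Three steps most likely to fail**

Step 17 (proposed new method). Several processes may divert it:
- The cuprate stage may open the allylic C5–O bond in an SN2' sense or remove the C5 proton.
- In the palladium stage the methyl group left on copper may pass to palladium and cap the bromide (hence the excess of 26).
- Copper salts may slow palladium turnover.
- Proton exchange between product and zinc enolate may erode C3 or move the side-chain double bond into conjugation with the lactone.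

The fallback uses known chemistry, sets out from 14 and returns at 29, and separates the two bond formations. Me2CuLi is added to 14 at −78 °C and the enolate is quenched with aqueous NH4Cl. After removal of all copper this gives the trans lactone (4S,5S)-5-[(2E,4E,6R)-6-(tert-butyldimethylsilyloxymethyl)deca-2,4-dien-2-yl]-4-methyloxolan-2-one F1. F1 is deprotonated with LiN(SiMe3)2 in THF at −78 °C, the lithium enolate is moved to zinc with ZnCl2, and it is coupled with 26 under Pd2(dba)3/P(t-Bu)3. This is the established palladium-catalysed alkenylation of a preformed ester zinc enolate, the alkenyl group again entering trans to the C4 methyl, and it gives 29.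

Step 18. Acid strong enough to open the dioxolane may dehydrate the unmasked ketol towards the conjugated trienone, ionise the dienylic carbinol (allylic transposition), or epimerise the centre next to the ketone. The fallback sets out from 25 and 14 and returns at 30, and it leaves the ketal out altogether. Ketone 25 replaces 26 in the coupling of step 17, since zinc ester enolates are known to tolerate ketone groups in palladium-catalysed couplings. This gives the bis-silyl ether of the target with the free ketone F2. Both silyl groups are then removed with pyridine-buffered HF·pyridine in THF at 0 °C, so no aqueous acid is needed.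

Step 8. Facial selectivity may be insufficient or opposite with this α-branched dienal, and methyl transfer from Me2Zn to the aldehyde may compete. The fallback sets out from 10 and returns at 12, and replaces the catalytic addition by oxidation and reagent-controlled reduction. Lithiated methyl propiolate (LiN(SiMe3)2, THF, −78 °C) adds to 10 without control to give the C4-epimeric propargylic alcohols F3. MnO2 in CH2Cl2 oxidises them to the 4-oxo-2-ynoate F4. Midland reduction with B-isopinocampheyl-9-borabicyclo[3.3.1]nonane prepared from (+)-α-pinene, the alkyne acting as the small group, should then give 12.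

**Further compounds**

F1 | step 17 | (4S,5S)-5-[(2E,4E,6R)-6-(tert-butyldimethylsilyloxymethyl)deca-2,4-dien-2-yl]-4-methyloxolan-2-one | CCCC[C@H](/C=C/C=C(\C)[C@H]1OC(=O)C[C@@H]1C)CO[Si](C)(C)C(C)(C)C
F2 | step 18 | (3S,4S,5S)-5-[(2E,4E,6R)-6-(tert-butyldimethylsilyloxymethyl)deca-2,4-dien-2-yl]-3-[(1E,3E,5S,6R)-2,6-dimethyl-7-oxo-5-(triethylsilyloxy)octa-1,3-dien-1-yl]-4-methyloxolan-2-one | CCCC[C@H](/C=C/C=C(\C)[C@H]1OC(=O)[C@@H](/C=C(C)/C=C/[C@H](O[Si](CC)(CC)CC)[C@@H](C)C(C)=O)[C@@H]1C)CO[Si](C)(C)C(C)(C)C
F3 | step 8 | methyl (5E,7E,9R)-9-(tert-butyldimethylsilyloxymethyl)-4-hydroxy-5-methyltrideca-5,7-dien-2-ynoate (both C4 epimers) | CCCC[C@H](/C=C/C=C(\C)C(O)C#CC(=O)OC)CO[Si](C)(C)C(C)(C)C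
F4 | step 8 | methyl (5E,7E,9R)-9-(tert-butyldimethylsilyloxymethyl)-5-methyl-4-oxotrideca-5,7-dien-2-ynoate | CCCC[C@H](/C=C/C=C(\C)C(=O)C#CC(=O)OC)CO[Si](C)(C)C(C)(C)C
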